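**Plan**

- Retrosynthetic cuts, in order: the acyl C–O bond of lactone D; the ring B bond between the ethyl-bearing carbon and the oxygen-bearing carbon (carbonyl-ene); the C9–C9a bond of ring A (alkyne hydroarylation); ring E at the pyrrole α-carbon (formylation, allylation–lactonisation); the bond from the pyrrole β-carbon to the side chain (rhodium 1,4-addition to furan-2(5H)-one) and the N-alkyl bond.
- Forward order: pyrrole 3-boronate → side chain as a trans butyrolactone, then opened to a silyloxy N-methoxy-N-methylamide → C5 formylation → ring E (methylene lactone) → ring A with the Z-propylidene group → ring E methyl → aldehyde → ring B → ring D.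
- Enabling feature: in ring B the ethyl-bearing carbon is allylic to the C8=C9 alkene of ring A and next to the O-bearing carbon of lactone D. This homoallylic alcohol is what an aldehyde and a Z-propylidene group on C9 give in an ene reaction that takes hydrogen from C8.
- Stereochemistry: the aryl-bound CH from (S)-BINAP–rhodium; the adjacent methyl by trans enolate alkylation on the lactone template; the ring E carbinol from a chiral chromium catalyst and its methyl by hydrogenation anti to the pyrrole; the Z alkene from anti hydroarylation; the CH–Et and CH–O centres from the ene transition state.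

Key step: step 14

Remark: rings are lettered A (azepine), B (carbocycle), C (pyrrole), D (fused lactone) and E (pendant lactone). Bicyclic intermediates use pyrrolo[1,2-a]azepine numbering (C1–C3, N4, C5–C9, C9a). All configurations are those of the given SMILES (CH–Et S, CH–O R, aryl-bound CH S, CH–Me of ring D R; ring E 2R,4R).

**Route**

Step 1
Reactants: 1 1-(triisopropylsilyl)-3-(4,4,5,5-tetramethyl-1,3,2-dioxaborolan-2-yl)-1H-pyrrole; 2 furan-2(5H)-one
Product: 3 (S)-4-[1-(triisopropylsilyl)-1H-pyrrol-3-yl]dihydrofuran-2(3H)-one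
Conditions: [Rh(OH)((S)-binap)]2 (3 mol % Rh), dioxane/H2O 10:1, 60 °C
Reagents that add atoms: none
Why: Rhodium-catalysed asymmetric 1,4-addition of an arylboron reagent to an unsaturated lactone; the pyrrolyl–rhodium species (monovalent rhodium) should insert the butenolide from the face left open by (S)-BINAP, the sense that gives (S)-3-arylcycloalkanones, and hydrolysis of the oxa-π-allyl releases the (S)-lactone.

Step 2
Reactants: 3 (S)-4-[1-(triisopropylsilyl)-1H-pyrrol-3-yl]dihydrofuran-2(3H)-one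
Product: 4 (S)-4-(1H-pyrrol-3-yl)dihydrofuran-2(3H)-one
Conditions: TBAF, THF, 0 °C
Reagents that add atoms: none
Why: Fluoride N-desilylation of an N-silylpyrrole; the lactone and its non-enolisable C4 stereocentre are not touched.

Step 3
Reactants: 5 but-1-yne; 6 1-chloro-4-iodobutane
Product: 7 8-chlorooct-3-yne
Conditions: n-BuLi, THF, −78 °C; then 6, DMPU, −78 °C → rt
Reagents that add atoms: none
Why: SN2 alkylation of lithium but-1-ynide, which displaces iodide much faster than chloride, so the chloride is kept as the handle for step 4.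

Step 4
Reactants: 4 (S)-4-(1H-pyrrol-3-yl)dihydrofuran-2(3H)-one; 7 8-chlorooct-3-yne
Product: 8 (S)-4-[1-(oct-5-yn-1-yl)-1H-pyrrol-3-yl]dihydrofuran-2(3H)-one
Conditions: NaH, DMF, 0 °C; then 7, NaI (10 mol %), rt → 50 °C
Reagents that add atoms: none
Why: N-alkylation of the sodium pyrrolide (N–H is the most acidic site) with in situ Finkelstein activation of the chloride; it is run before the α-methyl group is present so no epimerisable centre is exposed to base.

Step 5
Reactants: 8 (S)-4-[1-(oct-5-yn-1-yl)-1H-pyrrol-3-yl]dihydrofuran-2(3H)-one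
Product: 9 (3R,4S)-3-methyl-4-[1-(oct-5-yn-1-yl)-1H-pyrrol-3-yl]dihydrofuran-2(3H)-one
Conditions: LiN(iPr)2 (1.1 equiv), THF, −78 °C; MeI, −78 → −40 °C
Reagents that add atoms: iodomethane, CI
Why: Alkylation of the butyrolactone lithium enolate anti to the C4 pyrrolyl group, the usual outcome for 4-substituted butyrolactone enolates, should give the trans (3R,4S) lactone.

Step 6
Reactants: 9 (3R,4S)-3-methyl-4-[1-(oct-5-yn-1-yl)-1H-pyrrol-3-yl]dihydrofuran-2(3H)-one
Product: 10 (2R,3S)-4-hydroxy-N-methoxy-N,2-dimethyl-3-[1-(oct-5-yn-1-yl)-1H-pyrrol-3-yl]butanamide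
Conditions: MeNH(OMe)·HCl, AlMe3, CH2Cl2, 0 °C → rt
Reagents that add atoms: N,O-dimethylhydroxylamine hydrochloride, CNOC.Cl
Why: Aluminium amide aminolysis of a lactone opens the ring at the acyl carbon, leaves both stereocentres alone and frees the primary alcohol that will become the aldehyde.

Step 7
Reactants: 10 (2R,3S)-4-hydroxy-N-methoxy-N,2-dimethyl-3-[1-(oct-5-yn-1-yl)-1H-pyrrol-3-yl]butanamide
Product: 11 (2R,3S)-4-[(tert-butyldiphenylsilyl)oxy]-N-methoxy-N,2-dimethyl-3-[1-(oct-5-yn-1-yl)-1H-pyrrol-3-yl]butanamide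
Conditions: TBDPSCl, imidazole, DMF, 0 °C → rt
Reagents that add atoms: tert-butyl(chloro)diphenylsilane, CC(C)(C)[Si](Cl)(c1ccccc1)c1ccccc1
Why: Standard silylation of a primary alcohol, done at once so the γ-hydroxy amide cannot close back to the lactone; the robust silyl group is chosen to last through steps 8 to 11.

Step 8
Reactants: 11 (2R,3S)-4-[(tert-butyldiphenylsilyl)oxy]-N-methoxy-N,2-dimethyl-3-[1-(oct-5-yn-1-yl)-1H-pyrrol-3-yl]butanamide
Product: 13 (2R,3S)-4-[(tert-butyldiphenylsilyl)oxy]-3-[5-formyl-1-(oct-5-yn-1-yl)-1H-pyrrol-3-yl]-N-methoxy-N,2-dimethylbutanamide, via iminium chloride 12 (not isolated)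
Conditions: [Me2N=CHCl]Cl (1.2 equiv), CH2Cl2, −20 → 0 °C; then aq. NaOAc, rt
Reagents that add atoms: (chloromethylene)dimethyliminium chloride, C[N+](C)=CCl.[Cl-]; water, O
Why: Vilsmeier–Haack formylation of an N-alkylpyrrole at an α-carbon; C5 should be preferred because C2 lies between the N-CH2 group and the branched C3 side chain, and the formyl group then blocks C5 so that ring A can later close only at C2.

Step 9
Reactants: 13 (2R,3S)-4-[(tert-butyldiphenylsilyl)oxy]-3-[5-formyl-1-(oct-5-yn-1-yl)-1H-pyrrol-3-yl]-N-methoxy-N,2-dimethylbutanamide; 14 ethyl 2-(bromomethyl)acrylate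
Product: 16 (2R,3S)-4-[(tert-butyldiphenylsilyl)oxy]-N-methoxy-N,2-dimethyl-3-{5-[(R)-4-methylene-5-oxotetrahydrofuran-2-yl]-1-(oct-5-yn-1-yl)-1H-pyrrol-3-yl}butanamide, via hydroxy enoate 15 (not isolated)
Conditions: CrCl2 (10 mol %), chiral carbazole bis(oxazoline) ligand (12 mol %, the enantiomer that directs Re-face attack), Mn, Cp2ZrCl2, THF, rt
Reagents that add atoms: none
Why: Catalytic enantioselective Nozaki–Hiyama–Kishi-type 2-(alkoxycarbonyl)allylation; the ligand-bound allylchromium species (trivalent chromium) should add to the Re face of the aldehyde to set the (R)-carbinol, and the alkoxide then lactonises onto the ethyl ester.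

Step 10
Reactants: 16 (2R,3S)-4-[(tert-butyldiphenylsilyl)oxy]-N-methoxy-N,2-dimethyl-3-{5-[(R)-4-methylene-5-oxotetrahydrofuran-2-yl]-1-(oct-5-yn-1-yl)-1H-pyrrol-3-yl}butanamide
Product: 17 (2R,3S)-4-[(tert-butyldiphenylsilyl)oxy]-N-methoxy-N,2-dimethyl-3-{(Z)-3-[(R)-4-methylene-5-oxotetrahydrofuran-2-yl]-9-propylidene-6,7,8,9-tetrahydro-5H-pyrrolo[1,2-a]azepin-1-yl}butanamide
Conditions: Ph3PAuNTf2 (5 mol %), CH2Cl2, 0 °C → rt
Reagents that add atoms: none
Why: Gold-catalysed intramolecular alkyne hydroarylation; the only free pyrrole α-carbon attacks the alkyne carbon nearer the tether (7-exo-dig) anti to the metal (monovalent gold), and protodeauration with retention leaves hydrogen trans and ethyl cis to the pyrrole, which is the Z-propylidene group.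

Step 11
Reactants: 17 (2R,3S)-4-[(tert-butyldiphenylsilyl)oxy]-N-methoxy-N,2-dimethyl-3-{(Z)-3-[(R)-4-methylene-5-oxotetrahydrofuran-2-yl]-9-propylidene-6,7,8,9-tetrahydro-5H-pyrrolo[1,2-a]azepin-1-yl}butanamide
Product: 18 (2R,3S)-4-[(tert-butyldiphenylsilyl)oxy]-N-methoxy-N,2-dimethyl-3-{(Z)-3-[(2R,4R)-4-methyl-5-oxotetrahydrofuran-2-yl]-9-propylidene-6,7,8,9-tetrahydro-5H-pyrrolo[1,2-a]azepin-1-yl}butanamide
Conditions: RhCl(PPh3)3 (10 mol %), H2 (1 atm), toluene, rt
Reagents that add atoms: none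
Why: Homogeneous hydrogenation with RhCl(PPh3)3 should reduce the unhindered exo-methylene group and not the hindered trisubstituted alkene, adding hydrogen to the lactone face opposite the pyrrole so that the new methyl is cis to it (2R,4R).

Step 12
Reactants: 18 (2R,3S)-4-[(tert-butyldiphenylsilyl)oxy]-N-methoxy-N,2-dimethyl-3-{(Z)-3-[(2R,4R)-4-methyl-5-oxotetrahydrofuran-2-yl]-9-propylidene-6,7,8,9-tetrahydro-5H-pyrrolo[1,2-a]azepin-1-yl}butanamide
Product: 19 (2R,3S)-4-hydroxy-N-methoxy-N,2-dimethyl-3-{(Z)-3-[(2R,4R)-4-methyl-5-oxotetrahydrofuran-2-yl]-9-propylidene-6,7,8,9-tetrahydro-5H-pyrrolo[1,2-a]azepin-1-yl}butanamide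
Conditions: TBAF, AcOH (1:1), THF, 0 °C → rt
Reagents that add atoms: none
Why: Fluoride desilylation of a primary silyl ether, buffered with AcOH so that the alkoxide does not relactonise onto the amide and the alkenylpyrrole sees no strong acid.

Step 13
Reactants: 19 (2R,3S)-4-hydroxy-N-methoxy-N,2-dimethyl-3-{(Z)-3-[(2R,4R)-4-methyl-5-oxotetrahydrofuran-2-yl]-9-propylidene-6,7,8,9-tetrahydro-5H-pyrrolo[1,2-a]azepin-1-yl}butanamide
Product: 20 (2R,3S)-N-methoxy-N,2-dimethyl-3-{(Z)-3-[(2R,4R)-4-methyl-5-oxotetrahydrofuran-2-yl]-9-propylidene-6,7,8,9-tetrahydro-5H-pyrrolo[1,2-a]azepin-1-yl}-4-oxobutanamide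
Conditions: DMP, NaHCO3, CH2Cl2, 0 °C; crude product used directly
Reagents that add atoms: none
Why: Dess–Martin oxidation of a primary alcohol under bicarbonate buffer gives the α-aryl aldehyde without acid or base strong enough to epimerise C3 or isomerise the Z alkene.

Step 14
Reactants: 20 (2R,3S)-N-methoxy-N,2-dimethyl-3-{(Z)-3-[(2R,4R)-4-methyl-5-oxotetrahydrofuran-2-yl]-9-propylidene-6,7,8,9-tetrahydro-5H-pyrrolo[1,2-a]azepin-1-yl}-4-oxobutanamide
Product: 21 ring B carbinol with rings A, B, C and E: (2R)-N-methoxy-N-methyl-2-(ring B S-CH)propanamide in which ring B carries, from the pyrrole β-carbon, CH–arm (S), CH–OH (R) and CH–Et (S), ring A holds the C8=C9 alkene and the pyrrole α-carbon bears the (2R,4R)-4-methyl-5-oxotetrahydrofuran-2-yl group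
Conditions: Me2AlCl (3 equiv), CH2Cl2, −78 → −40 °C; aq. NaHCO3 quench at −40 °C
Reagents that add atoms: none
Why: Me2AlCl binds the aldehyde oxygen, the outer propylidene carbon (nucleophilic through the pyrrole nitrogen, with positive charge growing at C9) adds to the carbonyl carbon and in the same closed six-centre array a C8 hydrogen passes to oxygen, after which an Al–Me bond takes the proton as methane so no Brønsted acid is formed. The closest known reaction is the Me2AlCl-promoted type-two intramolecular carbonyl-ene (Prins-type) cyclisation of alkenyl aldehydes to homoallylic cyclohexanols. Ring B closes as a six-membered ring, exo with respect to the carbonyl and with both ene carbons inside the ring, through a chair-like (sofa) transition state. The Z geometry forces ethyl pseudoaxial, and the oxygen must lie over the C9–C8 unit to accept the hydrogen, which makes it axial and anti to ethyl, so the CH–Et carbon becomes S and the carbinol carbon R with OH trans to ethyl. The existing aryl-bound stereocentre selects the aldehyde face by keeping its amide-bearing arm equatorial, away from a 1,3-diaxial clash with ethyl, so OH ends cis to that arm as lactone D requires. The step needs the aldehyde to react in preference to the lactone E C–O bond, the amide and methyl transfer, and needs loss of the C8 hydrogen instead of the hydrogen on the ethyl-bearing carbon; low temperature, enough Me2AlCl to saturate the amide and lactone carbonyls, and the closed transition state should secure this.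

Step 15
Reactants: 21 ring B carbinol (cis γ-hydroxy N-methoxy-N-methylamide)
Product: 22 CNP0324368.1, the pentacyclic bis-lactone with ring D cis-fused to ring B
Conditions: PPTS (0.2 equiv), toluene, 40 °C
Reagents that add atoms: none
Why: Acid-catalysed lactonisation of a γ-hydroxy N-methoxy-N-methylamide whose hydroxyl and amide arm are cis on ring B (5-exo-trig acyl substitution); no stereocentre changes and the weak acid should leave lactone E and the ring A alkene alone.

**Compound list**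

1 | 1-(triisopropylsilyl)-3-(4,4,5,5-tetramethyl-1,3,2-dioxaborolan-2-yl)-1H-pyrrole | CC(C)[Si](C(C)C)(C(C)C)n1ccc(B2OC(C)(C)C(C)(C)O2)c1 | starting material
2 | furan-2(5H)-one | O=C1OCC=C1 | starting material
3 | (S)-4-[1-(triisopropylsilyl)-1H-pyrrol-3-yl]dihydrofuran-2(3H)-one | O=C1C[C@@H](c2ccn([Si](C(C)C)(C(C)C)C(C)C)c2)CO1 | intermediate
4 | (S)-4-(1H-pyrrol-3-yl)dihydrofuran-2(3H)-one | O=C1C[C@@H](c2cc[nH]c2)CO1 | intermediate
5 | but-1-yne | CCC#C | starting material
6 | 1-chloro-4-iodobutane | ClCCCCI | starting material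
7 | 8-chlorooct-3-yne | CCC#CCCCCCl | intermediate
8 | (S)-4-[1-(oct-5-yn-1-yl)-1H-pyrrol-3-yl]dihydrofuran-2(3H)-one | O=C1C[C@@H](c2ccn(CCCCC#CCC)c2)CO1 | intermediate
9 | (3R,4S)-3-methyl-4-[1-(oct-5-yn-1-yl)-1H-pyrrol-3-yl]dihydrofuran-2(3H)-one | O=C1[C@H](C)[C@@H](c2ccn(CCCCC#CCC)c2)CO1 | intermediate
10 | (2R,3S)-4-hydroxy-N-methoxy-N,2-dimethyl-3-[1-(oct-5-yn-1-yl)-1H-pyrrol-3-yl]butanamide | CON(C)C(=O)[C@H](C)[C@H](CO)c1ccn(CCCCC#CCC)c1 | intermediate
11 | (2R,3S)-4-[(tert-butyldiphenylsilyl)oxy]-N-methoxy-N,2-dimethyl-3-[1-(oct-5-yn-1-yl)-1H-pyrrol-3-yl]butanamide | CON(C)C(=O)[C@H](C)[C@H](CO[Si](c2ccccc2)(c2ccccc2)C(C)(C)C)c1ccn(CCCCC#CCC)c1 | intermediate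
12 | N,N-dimethyliminium chloride of aldehyde 13 (pyrrol-2-ylmethylidene dimethylammonium chloride) | CON(C)C(=O)[C@H](C)[C@H](CO[Si](c2ccccc2)(c2ccccc2)C(C)(C)C)c1cc(C=[N+](C)C)n(CCCCC#CCC)c1.[Cl-] | intermediate
13 | (2R,3S)-4-[(tert-butyldiphenylsilyl)oxy]-3-[5-formyl-1-(oct-5-yn-1-yl)-1H-pyrrol-3-yl]-N-methoxy-N,2-dimethylbutanamide | CON(C)C(=O)[C@H](C)[C@H](CO[Si](c2ccccc2)(c2ccccc2)C(C)(C)C)c1cc(C=O)n(CCCCC#CCC)c1 | intermediate
14 | ethyl 2-(bromomethyl)acrylate | C=C(CBr)C(=O)OCC | starting material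
15 | ethyl (R)-4-hydroxy-2-methylene-4-(pyrrol-2-yl)butanoate carrying the side chain and N-chain of 13 | CON(C)C(=O)[C@H](C)[C@H](CO[Si](c2ccccc2)(c2ccccc2)C(C)(C)C)c1cc([C@H](O)CC(=C)C(=O)OCC)n(CCCCC#CCC)c1 | intermediate
16 | (2R,3S)-4-[(tert-butyldiphenylsilyl)oxy]-N-methoxy-N,2-dimethyl-3-{5-[(R)-4-methylene-5-oxotetrahydrofuran-2-yl]-1-(oct-5-yn-1-yl)-1H-pyrrol-3-yl}butanamide | CON(C)C(=O)[C@H](C)[C@H](CO[Si](c2ccccc2)(c2ccccc2)C(C)(C)C)c1cc([C@H]3CC(=C)C(=O)O3)n(CCCCC#CCC)c1 | intermediate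
17 | (2R,3S)-4-[(tert-butyldiphenylsilyl)oxy]-N-methoxy-N,2-dimethyl-3-{(Z)-3-[(R)-4-methylene-5-oxotetrahydrofuran-2-yl]-9-propylidene-6,7,8,9-tetrahydro-5H-pyrrolo[1,2-a]azepin-1-yl}butanamide | CC/C=C1/CCCCn2c([C@H]3CC(=C)C(=O)O3)cc(c21)[C@@H](CO[Si](c4ccccc4)(c4ccccc4)C(C)(C)C)[C@@H](C)C(=O)N(C)OC | intermediate
18 | (2R,3S)-4-[(tert-butyldiphenylsilyl)oxy]-N-methoxy-N,2-dimethyl-3-{(Z)-3-[(2R,4R)-4-methyl-5-oxotetrahydrofuran-2-yl]-9-propylidene-6,7,8,9-tetrahydro-5H-pyrrolo[1,2-a]azepin-1-yl}butanamide | CC/C=C1/CCCCn2c([C@H]3C[C@@H](C)C(=O)O3)cc(c21)[C@@H](CO[Si](c4ccccc4)(c4ccccc4)C(C)(C)C)[C@@H](C)C(=O)N(C)OC | intermediate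
19 | (2R,3S)-4-hydroxy-N-methoxy-N,2-dimethyl-3-{(Z)-3-[(2R,4R)-4-methyl-5-oxotetrahydrofuran-2-yl]-9-propylidene-6,7,8,9-tetrahydro-5H-pyrrolo[1,2-a]azepin-1-yl}butanamide | CC/C=C1/CCCCn2c([C@H]3C[C@@H](C)C(=O)O3)cc(c21)[C@@H](CO)[C@@H](C)C(=O)N(C)OC | intermediate
20 | (2R,3S)-N-methoxy-N,2-dimethyl-3-{(Z)-3-[(2R,4R)-4-methyl-5-oxotetrahydrofuran-2-yl]-9-propylidene-6,7,8,9-tetrahydro-5H-pyrrolo[1,2-a]azepin-1-yl}-4-oxobutanamide (ene precursor) | CC/C=C1/CCCCn2c([C@H]3C[C@@H](C)C(=O)O3)cc(c21)[C@@H](C=O)[C@@H](C)C(=O)N(C)OC | intermediate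
21 | ring B carbinol (rings A, B, C, E; CH–Et S, CH–OH R, aryl-bound CH S, amide arm R, ring E 2R,4R) | CC[C@H]1C2=CCCCn3c([C@H]4C[C@@H](C)C(=O)O4)cc(c32)[C@@H]([C@@H]1O)[C@@H](C)C(=O)N(C)OC | intermediate
22 | CNP0324368.1 | CC[C@H]1C2=CCCCn3c([C@H]4C[C@@H](C)C(=O)O4)cc(c32)[C@H]2[C@@H]1OC(=O)[C@@H]2C | target

**Step count and weak points**

Total steps: 15. Longest linear sequence: 14 (steps 1, 2 and 4 to 15; step 3 is a one-step branch).

Steps most likely to fail:

1. Step 10. The ring may close through the eight-membered endo mode, attack at the hindered α-carbon may be slow, or traces of acid may isomerise the Z-alkenylpyrrole (Z to E, or the double bond moving into ring A). The fallback builds the same alkene by syn-carbopalladation under neutral conditions and sets out from 4. N-Alkylation of 4 with 6-iodohex-1-yne F1 (NaH, DMF) gives the hex-5-ynyl lactone F2. The operations of steps 5 to 9 follow: enolate methylation with 2.1 equiv LiN(iPr)2 so that the acetylide is formed and left unmethylated at −78 °C, then aluminium amide aminolysis, silylation, formylation and the chromium-catalysed allylation. They lead through the trans-methyl lactone F3, the hydroxy amide F4, the silyl ether F5 and the pyrrole aldehyde F6 to the methylene lactone F7. N-Iodosuccinimide iodinates the one free pyrrole α-carbon to give the α-iodopyrrole F8. Pd(PPh3)4 (zerovalent palladium) with slow addition of EtZnCl then closes ring A by 7-exo-dig syn-carbopalladation and couples the alkenylpalladium with ethyl (Negishi coupling), which places ethyl cis to the pyrrole. The route is rejoined at 17.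

2. Step 14. The aluminium Lewis acid may ionise the lactone E C–O bond at the pyrrole-bound carbon (loss of configuration there), transfer methyl to the aldehyde, or let the aldehyde α-carbon epimerise before closure. The fallback keeps the same ene closure but builds ring E last and sets out from 13. Cyclisation of 13 with Ph3PAuNTf2 gives the Z-propylidene pyrroloazepine carbaldehyde F9. Buffered desilylation gives the primary alcohol F10 and Dess–Martin oxidation the dialdehyde F11. The aliphatic aldehyde of F11 undergoes the Me2AlCl ene closure to the ring B carbinol F12. The formyl group, a vinylogous formamide with no ene partner, deactivates the pyrrole-bound carbon and leaves no C–O bond to ionise. PPTS closes ring D to the tetracyclic lactone aldehyde F13. The chromium-catalysed allylation of step 9 then gives the methylene lactone F14, and hydrogenation with RhCl(PPh3)3 as in step 11 returns to the route at 22.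

3. Step 9. Allyl transfer to the electron-rich, hindered pyrrole aldehyde may be slow or poorly face-selective, and the later hydrogenation may not fully control the methyl-bearing carbon. The fallback takes that methyl centre from the chiral pool and the carbinol from a ketone reduction, and sets out from 11. (R)-4-Methoxy-3-methyl-4-oxobutanoic acid F15 is converted with oxalyl chloride into methyl (R)-4-chloro-2-methyl-4-oxobutanoate F16. Friedel–Crafts acylation of 11 at C5 without a Lewis acid (2,6-lutidine, toluene, 80 °C) gives the γ-keto ester F17. CBS reduction with the (S)-oxazaborolidine and catecholborane should give the (R)-carbinol, which lactonises with loss of methanol to the cis-lactone F18. The gold-catalysed cyclisation of step 10 applied to F18 returns to the route at 18.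

**Further compounds**

F1 | step 10 | 6-iodohex-1-yne | C#CCCCCI
F2 | step 10 | (S)-4-[1-(hex-5-yn-1-yl)-1H-pyrrol-3-yl]dihydrofuran-2(3H)-one | O=C1C[C@@H](c2ccn(CCCCC#C)c2)CO1
F3 | step 10 | (3R,4S)-4-[1-(hex-5-yn-1-yl)-1H-pyrrol-3-yl]-3-methyldihydrofuran-2(3H)-one | O=C1[C@H](C)[C@@H](c2ccn(CCCCC#C)c2)CO1
F4 | step 10 | (2R,3S)-3-[1-(hex-5-yn-1-yl)-1H-pyrrol-3-yl]-4-hydroxy-N-methoxy-N,2-dimethylbutanamide | CON(C)C(=O)[C@H](C)[C@H](CO)c1ccn(CCCCC#C)c1
F5 | step 10 | (2R,3S)-4-[(tert-butyldiphenylsilyl)oxy]-3-[1-(hex-5-yn-1-yl)-1H-pyrrol-3-yl]-N-methoxy-N,2-dimethylbutanamide | CON(C)C(=O)[C@H](C)[C@H](CO[Si](c2ccccc2)(c2ccccc2)C(C)(C)C)c1ccn(CCCCC#C)c1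
F6 | step 10 | (2R,3S)-4-[(tert-butyldiphenylsilyl)oxy]-3-[5-formyl-1-(hex-5-yn-1-yl)-1H-pyrrol-3-yl]-N-methoxy-N,2-dimethylbutanamide | CON(C)C(=O)[C@H](C)[C@H](CO[Si](c2ccccc2)(c2ccccc2)C(C)(C)C)c1cc(C=O)n(CCCCC#C)c1
F7 | step 10 | (2R,3S)-4-[(tert-butyldiphenylsilyl)oxy]-3-{1-(hex-5-yn-1-yl)-5-[(R)-4-methylene-5-oxotetrahydrofuran-2-yl]-1H-pyrrol-3-yl}-N-methoxy-N,2-dimethylbutanamide | CON(C)C(=O)[C@H](C)[C@H](CO[Si](c2ccccc2)(c2ccccc2)C(C)(C)C)c1cc([C@H]3CC(=C)C(=O)O3)n(CCCCC#C)c1
F8 | step 10 | (2R,3S)-4-[(tert-butyldiphenylsilyl)oxy]-3-{1-(hex-5-yn-1-yl)-2-iodo-5-[(R)-4-methylene-5-oxotetrahydrofuran-2-yl]-1H-pyrrol-3-yl}-N-methoxy-N,2-dimethylbutanamide | CON(C)C(=O)[C@H](C)[C@H](CO[Si](c2ccccc2)(c2ccccc2)C(C)(C)C)c1cc([C@H]3CC(=C)C(=O)O3)n(CCCCC#C)c1I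
F9 | step 14 | (2R,3S)-4-[(tert-butyldiphenylsilyl)oxy]-3-[(Z)-3-formyl-9-propylidene-6,7,8,9-tetrahydro-5H-pyrrolo[1,2-a]azepin-1-yl]-N-methoxy-N,2-dimethylbutanamide | CC/C=C1/CCCCn2c(C=O)cc(c21)[C@@H](CO[Si](c3ccccc3)(c3ccccc3)C(C)(C)C)[C@@H](C)C(=O)N(C)OC
F10 | step 14 | (2R,3S)-3-[(Z)-3-formyl-9-propylidene-6,7,8,9-tetrahydro-5H-pyrrolo[1,2-a]azepin-1-yl]-4-hydroxy-N-methoxy-N,2-dimethylbutanamide | CC/C=C1/CCCCn2c(C=O)cc(c21)[C@@H](CO)[C@@H](C)C(=O)N(C)OC
F11 | step 14 | (2R,3S)-3-[(Z)-3-formyl-9-propylidene-6,7,8,9-tetrahydro-5H-pyrrolo[1,2-a]azepin-1-yl]-N-methoxy-N,2-dimethyl-4-oxobutanamide | CC/C=C1/CCCCn2c(C=O)cc(c21)[C@@H](C=O)[C@@H](C)C(=O)N(C)OC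
F12 | step 14 | ring B carbinol with a formyl group in place of ring E (configurations as in 21) | CC[C@H]1C2=CCCCn3c(C=O)cc(c32)[C@@H]([C@@H]1O)[C@@H](C)C(=O)N(C)OC
F13 | step 14 | tetracyclic lactone aldehyde (rings A to D of the target, formyl on the pyrrole α-carbon) | CC[C@H]1C2=CCCCn3c(C=O)cc(c32)[C@H]2[C@@H]1OC(=O)[C@@H]2C
F14 | step 14 | target analogue with an (R)-4-methylene-5-oxotetrahydrofuran-2-yl ring E | CC[C@H]1C2=CCCCn3c([C@H]4CC(=C)C(=O)O4)cc(c32)[C@H]2[C@@H]1OC(=O)[C@@H]2C
F15 | step 9 | (R)-4-methoxy-3-methyl-4-oxobutanoic acid | COC(=O)[C@H](C)CC(=O)O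
F16 | step 9 | methyl (R)-4-chloro-2-methyl-4-oxobutanoate | COC(=O)[C@H](C)CC(=O)Cl
F17 | step 9 | methyl (R)-2-methyl-4-oxo-4-(pyrrol-2-yl)butanoate carrying the side chain and N-chain of 11 | CON(C)C(=O)[C@H](C)[C@H](CO[Si](c2ccccc2)(c2ccccc2)C(C)(C)C)c1cc(C(=O)C[C@@H](C)C(=O)OC)n(CCCCC#CCC)c1
F18 | step 9 | (2R,3S)-4-[(tert-butyldiphenylsilyl)oxy]-N-methoxy-N,2-dimethyl-3-{5-[(2R,4R)-4-methyl-5-oxotetrahydrofuran-2-yl]-1-(oct-5-yn-1-yl)-1H-pyrrol-3-yl}butanamide | CON(C)C(=O)[C@H](C)[C@H](CO[Si](c2ccccc2)(c2ccccc2)C(C)(C)C)c1cc([C@H]3C[C@@H](C)C(=O)O3)n(CCCCC#CCC)c1
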